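Lower ring C carries O1 on C8a and a hydroxyl on C4, with C2–C3 between them, so ring A plus C4 is a salicylaldehyde and C2–C3 a nitroalkene. Disconnecting O1–C2 and C3–C4 lets one organocatalytic oxa-Michael–Henry domino reaction close ring C and set C2, C3 and C4 at once; the nitro group is afterwards exchanged for the cis hydroxyl through the C3 ketone. The precursor is a 3,4-bis(benzyloxy)salicylaldehyde bearing at C5 the perbenzylated (2R,3R,4R)-flavan-3-ol upper unit, which is assembled beforehand by rhodium-catalysed asymmetric arylation of a coumarin, lactone opening and Mitsunobu ring closure.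

Key step: step 17

Assumption: the sense of induction of the rhodium–SEGPHOS catalyst (step 7) is assigned by analogy with simpler coumarins; the mirror-image ligand would be used if the opposite sense were found. For the squaramide catalyst (step 17), the pseudoenantiomer that furnishes 26 is the one used.

In the names below, "upper unit" means the (2R,3R,4R)-3,7,8-tris(benzyloxy)-2-[3,4-bis(benzyloxy)phenyl]chroman-4-yl group (2,3-cis-3,4-trans; 4S in 20).

Step 1
Reactants: 1 2,3,4-trihydroxybenzaldehyde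
Product: 2 2,3-dihydroxy-4-(methoxymethoxy)benzaldehyde
Conditions: MOMCl (1.0 equiv), K2CO3 (1.0 equiv), acetone, 0 °C → rt
Reagents that add atoms: chloromethyl methyl ether, COCCl
Why: Williamson etherification is expected at the 4-hydroxyl because it is the most acidic (para to the formyl group) while the 2-hydroxyl is held in a hydrogen bond to the carbonyl, so one equivalent of base and electrophile should give the mono-ether.

Step 2
Reactants: 2 2,3-dihydroxy-4-(methoxymethoxy)benzaldehyde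
Product: 3 2,3-bis(benzyloxy)-4-(methoxymethoxy)benzaldehyde
Conditions: BnBr (2.5 equiv), K2CO3, DMF, 60 °C
Reagents that add atoms: benzyl bromide, BrCc1ccccc1
Why: Exhaustive Williamson benzylation of the two remaining phenols in warm DMF, conditions under which the acetal-type MOM ether is inert.

Step 3
Reactants: 3 2,3-bis(benzyloxy)-4-(methoxymethoxy)benzaldehyde
Product: 5 2,3-bis(benzyloxy)-4-(methoxymethoxy)phenol, via aryl formate 4 (not isolated)
Conditions: mCPBA, CH2Cl2, 0 °C → rt; then K2CO3 (cat.), MeOH, rt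
Reagents that add atoms: 3-chloroperoxybenzoic acid, OOC(=O)c1cccc(Cl)c1
Why: Baeyer–Villiger (Dakin-type) oxidation of an electron-rich benzaldehyde proceeds by aryl migration to the formate, which mild methanolysis cleaves to the phenol without touching benzyl or MOM ethers.

Step 4
Reactants: 5 2,3-bis(benzyloxy)-4-(methoxymethoxy)phenol
Product: 6 2,3-bis(benzyloxy)-4-(methoxymethoxy)phenyl trifluoromethanesulfonate
Conditions: Tf2O, pyridine, CH2Cl2, 0 °C
Reagents that add atoms: trifluoromethanesulfonic anhydride, O=S(=O)(OS(=O)(=O)C(F)(F)F)C(F)(F)F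
Why: Standard O-sulfonylation of a phenol turns the C–O bond into a cross-coupling handle at the position marked by the former formyl group.

Step 5
Reactants: 6 2,3-bis(benzyloxy)-4-(methoxymethoxy)phenyl trifluoromethanesulfonate
Product: 8 [2,3-bis(benzyloxy)-4-(methoxymethoxy)phenyl]boronic acid, via pinacol boronate 7 (not isolated)
Conditions: B2pin2, PdCl2(dppf) (5 mol %), KOAc, dioxane, 85 °C; then NaIO4, NH4OAc, acetone/H2O, rt
Reagents that add atoms: bis(pinacolato)diboron, CC1(C)OB(OC1(C)C)B1OC(C)(C)C(C)(C)O1; water, O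
Why: Miyaura borylation of the aryl triflate followed by periodate cleavage of the pinacol ester gives the free boronic acid needed for base-free rhodium catalysis.

Step 6
Reactants: 9 7,8-dihydroxycoumarin
Product: 10 7,8-bis(benzyloxy)coumarin
Conditions: BnBr (2.4 equiv), K2CO3, DMF, 60 °C
Reagents that add atoms: benzyl bromide, BrCc1ccccc1
Why: Williamson benzylation of both phenols, with the lactone surviving carbonate in DMF.

Step 7
Reactants: 10 7,8-bis(benzyloxy)coumarin; 8 [2,3-bis(benzyloxy)-4-(methoxymethoxy)phenyl]boronic acid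
Product: 11 (4S)-7,8-bis(benzyloxy)-4-[2,3-bis(benzyloxy)-4-(methoxymethoxy)phenyl]chroman-2-one
Conditions: 8 (3 equiv), Rh(acac)(C2H4)2 (3 mol %), (S)-SEGPHOS (3.3 mol %), dioxane/H2O (10:1), 60 °C
Reagents that add atoms: none
Why: Hayashi–Miyaura asymmetric 1,4-addition, in which the aryl–rhodium species carrying (S)-SEGPHOS inserts the coumarin C3–C4 double bond on one face and hydrolysis of the oxa-π-allyl releases the lactone, so the ligand should set C4 as S while the absence of base keeps the lactone closed.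

Step 8
Reactants: 11 (4S)-4-aryl-7,8-bis(benzyloxy)chroman-2-one
Product: 12 (3R,4S)-7,8-bis(benzyloxy)-4-[2,3-bis(benzyloxy)-4-(methoxymethoxy)phenyl]-3-hydroxychroman-2-one (3,4-trans)
Conditions: KN(SiMe3)2, THF, −78 °C; then 3-phenyl-2-(phenylsulfonyl)oxaziridine, −78 °C; AcOH
Reagents that add atoms: 3-phenyl-2-(phenylsulfonyl)oxaziridine, O=S(=O)(N1OC1c1ccccc1)c1ccccc1
Why: Davis oxidation of the lactone potassium enolate, in which the oxaziridine approaches the face opposite the C4 aryl group and so should set the 3-hydroxyl trans to it (3R).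

Step 9
Reactants: 12 (3R,4S)-3-hydroxy lactone
Product: 13 (3R,4S)-3,7,8-tris(benzyloxy)-4-[2,3-bis(benzyloxy)-4-(methoxymethoxy)phenyl]chroman-2-one
Conditions: BnBr, Ag2O, CH2Cl2, rt, dark
Reagents that add atoms: benzyl bromide, BrCc1ccccc1
Why: Silver oxide-mediated Williamson benzylation is essentially neutral and therefore should avoid epimerisation at C3 or opening of the aryl ester.

Step 10
Reactants: 13 (3R,4S)-3-benzyloxy lactone
Product: 14 (2R,3R)-2-(benzyloxy)-3-[3,4-bis(benzyloxy)-2-hydroxyphenyl]-3-[2,3-bis(benzyloxy)-4-(methoxymethoxy)phenyl]-N-methoxy-N-methylpropanamide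
Conditions: MeNH(OMe)·HCl, i-PrMgCl, THF, −20 → 0 °C
Reagents that add atoms: N,O-dimethylhydroxylamine hydrochloride, CNOC.Cl
Why: Weinreb aminolysis by the chloromagnesium amide opens the activated aryl lactone at low temperature and frees the ring A phenol needed for the later ring closure.

Step 11
Reactants: 14 Weinreb amide; 15 1,2-bis(benzyloxy)-4-bromobenzene
Product: 17 (2R,3R)-2-(benzyloxy)-1-[3,4-bis(benzyloxy)phenyl]-3-[3,4-bis(benzyloxy)-2-hydroxyphenyl]-3-[2,3-bis(benzyloxy)-4-(methoxymethoxy)phenyl]propan-1-one, via aryllithium 16 (not isolated)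
Conditions: 15 (3 equiv), n-BuLi, THF, −78 °C; then 14, −78 → −40 °C; aq. NH4Cl
Reagents that add atoms: none
Why: Bromine–lithium exchange gives the aryllithium, one equivalent of which deprotonates the phenol while a second adds to the Weinreb amide, whose chelated tetrahedral adduct prevents over-addition.

Step 12
Reactants: 17 α-benzyloxy aryl ketone
Product: 18 (1S,2R,3R)-2-(benzyloxy)-1-[3,4-bis(benzyloxy)phenyl]-3-[3,4-bis(benzyloxy)-2-hydroxyphenyl]-3-[2,3-bis(benzyloxy)-4-(methoxymethoxy)phenyl]propan-1-ol (1,2-anti)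
Conditions: Zn(BH4)2, Et2O/CH2Cl2, −30 → 0 °C
Reagents that add atoms: none
Why: Chelation-controlled reduction (Cram chelate model), in which zinc bridges the carbonyl and the α-benzyloxy oxygen and hydride enters past the small α-hydrogen, should give the 1,2-anti alcohol (1S).

Step 13
Reactants: 18 anti phenol-alcohol
Product: 19 (2R,3R,4S)-3,7,8-tris(benzyloxy)-2-[3,4-bis(benzyloxy)phenyl]-4-[2,3-bis(benzyloxy)-4-(methoxymethoxy)phenyl]chroman (2,3-cis-3,4-trans)
Conditions: PPh3, DIAD, THF, 0 °C → rt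
Reagents that add atoms: none
Why: Intramolecular Mitsunobu etherification, in which the phenoxide displaces the activated benzylic oxygen with inversion while the adjacent benzyloxy group disfavours ionisation, should convert the anti alcohol into the 2,3-cis flavan (2R).

Step 14
Reactants: 19 MOM-protected 4-arylflavan
Product: 20 2,3-bis(benzyloxy)-4-(upper unit)phenol
Conditions: 2 M HCl, MeOH/THF, 40 °C
Reagents that add atoms: none
Why: Acid-catalysed cleavage of the aryl MOM acetal is much faster than any ionisation of benzyl or flavan ethers, so only the phenol para to the upper unit should be freed.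

Step 15
Reactants: 20 2,3-bis(benzyloxy)-4-(upper unit)phenol
Product: 22 3,4-bis(benzyloxy)-2-hydroxy-5-(upper unit)benzaldehyde, via salicyl alcohol 21 (not isolated)
Conditions: MgCl2, Et3N, (CH2O)n, THF, reflux; then 1 M HCl
Reagents that add atoms: formaldehyde (as paraformaldehyde), C=O
Why: Magnesium-mediated ortho-formylation (Casnati–Skattebøl reaction), in which the magnesium phenoxide delivers formaldehyde to the only free ortho position and a second equivalent of formaldehyde oxidises the hydroxymethyl intermediate by hydride transfer.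

Step 16
Reactants: 23 4-(benzyloxy)benzaldehyde
Product: 24 (E)-1-(benzyloxy)-4-(2-nitrovinyl)benzene
Conditions: MeNO2, NH4OAc, AcOH, 100 °C
Reagents that add atoms: nitromethane, C[N+](=O)[O-]
Why: Henry condensation followed by dehydration under ammonium acetate catalysis should give the conjugated (E)-nitroalkene.

Step 17
Reactants: 22 3,4-bis(benzyloxy)-2-hydroxy-5-(upper unit)benzaldehyde; 24 (E)-1-(benzyloxy)-4-(2-nitrovinyl)benzene
Product: 26 (2R,3S,4R)-7,8-bis(benzyloxy)-2-[4-(benzyloxy)phenyl]-3-nitro-6-(upper unit)chroman-4-ol (2,3-trans-3,4-trans), via oxa-Michael adduct 25 (not isolated)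
Conditions: 24 (1.5 equiv), quinidine- or quinine-derived 3,5-bis(trifluoromethyl)phenyl squaramide (10 mol %; whichever series gives the 2R configuration), toluene, 0 °C
Reagents that add atoms: none
Why: The quinuclidine nitrogen of the bifunctional catalyst deprotonates the phenol of 22 while the squaramide N–H bonds hold the nitro group of 24, so the phenoxide adds to the β-carbon (O1–C2) and the resulting nitronate adds to the neighbouring aldehyde (C3–C4); the closest known reaction type is the amine–squaramide or amine–thiourea catalysed oxa-Michael–Henry domino reaction of salicylaldehydes with β-nitrostyrenes to 2-aryl-3-nitrochroman-4-ols. Ring C is closed by the Henry step in a 6-exo-trig mode, the oxa-Michael step being intermolecular. C2 is set by the catalyst, which exposes one face of the hydrogen-bonded nitroalkene, the resident upper unit being too remote to interfere. C3 and C4 are set under thermodynamic control, since the nitro-bearing carbon is epimerisable and the Henry closure reversible, which should funnel the material into the all-equatorial isomer with the nitro group trans to both neighbours and the C2 aryl group cis to the C4 hydroxyl. The step needs addition to win over dehydration to the 3-nitro-2H-chromene, which low temperature and the weakly basic catalyst should secure, and it needs a single phenol and a single aldehyde, which the fully benzylated substrate provides.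

Step 18
Reactants: 26 3-nitrochroman-4-ol
Product: 27 O4-tert-butyldimethylsilyl ether of 26, (2R,3R,4R) by CIP with all stereocentres unchanged (the C3 descriptor changes only because silicon outranks carbon)
Conditions: TBSOTf, 2,6-lutidine, CH2Cl2, −78 → 0 °C
Reagents that add atoms: tert-butyldimethylsilyl trifluoromethanesulfonate, CC(C)(C)[Si](C)(C)OS(=O)(=O)C(F)(F)F
Why: Silylation of the C4 hydroxyl under weakly basic conditions shuts down the retro-Henry pathway and adds bulk on the face that must later be shielded.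

Step 19
Reactants: 27 silyl-protected nitro compound
Product: 28 (2R,4R)-7,8-bis(benzyloxy)-2-[4-(benzyloxy)phenyl]-4-(tert-butyldimethylsilyloxy)-6-(upper unit)chroman-3-one oxime (oxime geometry immaterial)
Conditions: SnCl2, PhSH, Et3N, MeCN/THF, rt
Reagents that add atoms: none
Why: Tin thiolate reduction of a secondary nitro group stops at the oxime and is fast at room temperature, so the C2 and C4 stereocentres and the silyl ether should be preserved.

Step 20
Reactants: 28 oxime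
Product: 29 (2R,4R)-7,8-bis(benzyloxy)-2-[4-(benzyloxy)phenyl]-4-(tert-butyldimethylsilyloxy)-6-(upper unit)chroman-3-one (2,4-cis)
Conditions: TiCl3 (aq.), NH4OAc, THF/H2O, rt
Reagents that add atoms: water, O
Why: Reductive deoximation, in which TiCl3 cleaves the N–O bond and the resulting imine hydrolyses in the buffered medium, is mild enough for the silyl ether and the epimerisable C2.

Step 21
Reactants: 29 C3 ketone
Product: 30 (2R,3S,4R)-7,8-bis(benzyloxy)-2-[4-(benzyloxy)phenyl]-4-(tert-butyldimethylsilyloxy)-6-(upper unit)chroman-3-ol (2,3-cis-3,4-cis; the 3S descriptor reflects silicon priority)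
Conditions: LiBH(s-Bu)3, THF, −78 °C; aq. NH4Cl
Reagents that add atoms: none
Why: The bulky hydride should attack the C3 ketone from the face opposite the cis-disposed C2 aryl and C4 silyloxy groups (equatorial attack), giving the axial C3 alcohol cis to both neighbours, as in the known reduction of flavan-3-ones to 2,3-cis flavan-3-ols.

Step 22
Reactants: 30 all-cis silyl ether
Product: 31 (2R,3R,4R)-7,8-bis(benzyloxy)-2-[4-(benzyloxy)phenyl]-6-(upper unit)chroman-3,4-diol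
Conditions: Bu4NF, THF, 0 °C → rt
Reagents that add atoms: none
Why: Fluoride-induced cleavage of the silyl ether is selective and leaves benzyl ethers and stereocentres untouched.

Step 23
Reactants: 31 octabenzyl ether of the target
Product: 32 (2R,3R,4R)-6-[(2R,3R,4S)-2-(3,4-dihydroxyphenyl)-3,7,8-trihydroxychroman-4-yl]-2-(4-hydroxyphenyl)chroman-3,4,7,8-tetrol (CNP0174688.1)
Conditions: H2 (1 atm), Pd(OH)2/C, THF/MeOH, rt
Reagents that add atoms: none
Why: Hydrogenolysis of the eight benzyl ethers over Pd(OH)2/C in a neutral medium should spare the benzylic C4 hydroxyl and the C4–C6 interflavan bond.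

Compound list

1 | 2,3,4-trihydroxybenzaldehyde | O=Cc1ccc(O)c(O)c1O | starting material
2 | 2,3-dihydroxy-4-(methoxymethoxy)benzaldehyde | O=Cc1ccc(OCOC)c(O)c1O | intermediate
3 | 2,3-bis(benzyloxy)-4-(methoxymethoxy)benzaldehyde | O=Cc1ccc(OCOC)c(OCc9ccccc9)c1OCc9ccccc9 | intermediate
4 | 2,3-bis(benzyloxy)-4-(methoxymethoxy)phenyl formate | O=COc1ccc(OCOC)c(OCc9ccccc9)c1OCc9ccccc9 | intermediate (not isolated)
5 | 2,3-bis(benzyloxy)-4-(methoxymethoxy)phenol | Oc1ccc(OCOC)c(OCc9ccccc9)c1OCc9ccccc9 | intermediate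
6 | 2,3-bis(benzyloxy)-4-(methoxymethoxy)phenyl trifluoromethanesulfonate | O=S(=O)(Oc1ccc(OCOC)c(OCc9ccccc9)c1OCc9ccccc9)C(F)(F)F | intermediate
7 | 2-[2,3-bis(benzyloxy)-4-(methoxymethoxy)phenyl]-4,4,5,5-tetramethyl-1,3,2-dioxaborolane | CC1(C)OB(OC1(C)C)c1ccc(OCOC)c(OCc9ccccc9)c1OCc9ccccc9 | intermediate (not isolated)
8 | [2,3-bis(benzyloxy)-4-(methoxymethoxy)phenyl]boronic acid | OB(O)c1ccc(OCOC)c(OCc9ccccc9)c1OCc9ccccc9 | intermediate
9 | 7,8-dihydroxycoumarin | O=c1ccc2ccc(O)c(O)c2o1 | starting material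
10 | 7,8-bis(benzyloxy)coumarin | O=c1ccc2ccc(OCc9ccccc9)c(OCc9ccccc9)c2o1 | intermediate
11 | (4S)-7,8-bis(benzyloxy)-4-[2,3-bis(benzyloxy)-4-(methoxymethoxy)phenyl]chroman-2-one | COCOc1ccc([C@H]4c5ccc(OCc9ccccc9)c(OCc9ccccc9)c5OC(=O)C4)c(OCc9ccccc9)c1OCc9ccccc9 | intermediate
12 | (3R,4S)-7,8-bis(benzyloxy)-4-[2,3-bis(benzyloxy)-4-(methoxymethoxy)phenyl]-3-hydroxychroman-2-one | COCOc1ccc([C@H]4c5ccc(OCc9ccccc9)c(OCc9ccccc9)c5OC(=O)[C@@H]4O)c(OCc9ccccc9)c1OCc9ccccc9 | intermediate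
13 | (3R,4S)-3,7,8-tris(benzyloxy)-4-[2,3-bis(benzyloxy)-4-(methoxymethoxy)phenyl]chroman-2-one | COCOc1ccc([C@H]4c5ccc(OCc9ccccc9)c(OCc9ccccc9)c5OC(=O)[C@@H]4OCc9ccccc9)c(OCc9ccccc9)c1OCc9ccccc9 | intermediate
14 | (2R,3R)-2-(benzyloxy)-3-[3,4-bis(benzyloxy)-2-hydroxyphenyl]-3-[2,3-bis(benzyloxy)-4-(methoxymethoxy)phenyl]-N-methoxy-N-methylpropanamide | COCOc1ccc([C@H]([C@@H](OCc9ccccc9)C(=O)N(C)OC)c5ccc(OCc9ccccc9)c(OCc9ccccc9)c5O)c(OCc9ccccc9)c1OCc9ccccc9 | intermediate
15 | 1,2-bis(benzyloxy)-4-bromobenzene | Brc1ccc(OCc9ccccc9)c(OCc9ccccc9)c1 | starting material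
16 | [3,4-bis(benzyloxy)phenyl]lithium | [Li]c1ccc(OCc9ccccc9)c(OCc9ccccc9)c1 | intermediate (not isolated)
17 | (2R,3R)-2-(benzyloxy)-1-[3,4-bis(benzyloxy)phenyl]-3-[3,4-bis(benzyloxy)-2-hydroxyphenyl]-3-[2,3-bis(benzyloxy)-4-(methoxymethoxy)phenyl]propan-1-one | COCOc1ccc([C@H]([C@@H](OCc9ccccc9)C(=O)c6ccc(OCc9ccccc9)c(OCc9ccccc9)c6)c5ccc(OCc9ccccc9)c(OCc9ccccc9)c5O)c(OCc9ccccc9)c1OCc9ccccc9 | intermediate
18 | (1S,2R,3R)-2-(benzyloxy)-1-[3,4-bis(benzyloxy)phenyl]-3-[3,4-bis(benzyloxy)-2-hydroxyphenyl]-3-[2,3-bis(benzyloxy)-4-(methoxymethoxy)phenyl]propan-1-ol | COCOc1ccc([C@H]([C@@H](OCc9ccccc9)[C@@H](O)c6ccc(OCc9ccccc9)c(OCc9ccccc9)c6)c5ccc(OCc9ccccc9)c(OCc9ccccc9)c5O)c(OCc9ccccc9)c1OCc9ccccc9 | intermediate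
19 | (2R,3R,4S)-3,7,8-tris(benzyloxy)-2-[3,4-bis(benzyloxy)phenyl]-4-[2,3-bis(benzyloxy)-4-(methoxymethoxy)phenyl]chroman | COCOc1ccc([C@H]4c5ccc(OCc9ccccc9)c(OCc9ccccc9)c5O[C@H](c6ccc(OCc9ccccc9)c(OCc9ccccc9)c6)[C@@H]4OCc9ccccc9)c(OCc9ccccc9)c1OCc9ccccc9 | intermediate
20 | 2,3-bis(benzyloxy)-4-[(2R,3R,4S)-3,7,8-tris(benzyloxy)-2-[3,4-bis(benzyloxy)phenyl]chroman-4-yl]phenol | Oc1ccc([C@H]4c5ccc(OCc9ccccc9)c(OCc9ccccc9)c5O[C@H](c6ccc(OCc9ccccc9)c(OCc9ccccc9)c6)[C@@H]4OCc9ccccc9)c(OCc9ccccc9)c1OCc9ccccc9 | intermediate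
21 | 2,3-bis(benzyloxy)-6-(hydroxymethyl)-4-[(2R,3R,4R)-3,7,8-tris(benzyloxy)-2-[3,4-bis(benzyloxy)phenyl]chroman-4-yl]phenol | OCc1cc([C@H]4c5ccc(OCc9ccccc9)c(OCc9ccccc9)c5O[C@H](c6ccc(OCc9ccccc9)c(OCc9ccccc9)c6)[C@@H]4OCc9ccccc9)c(OCc9ccccc9)c(OCc9ccccc9)c1O | intermediate (not isolated)
22 | 3,4-bis(benzyloxy)-2-hydroxy-5-[(2R,3R,4R)-3,7,8-tris(benzyloxy)-2-[3,4-bis(benzyloxy)phenyl]chroman-4-yl]benzaldehyde | O=Cc1cc([C@H]4c5ccc(OCc9ccccc9)c(OCc9ccccc9)c5O[C@H](c6ccc(OCc9ccccc9)c(OCc9ccccc9)c6)[C@@H]4OCc9ccccc9)c(OCc9ccccc9)c(OCc9ccccc9)c1O | intermediate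
23 | 4-(benzyloxy)benzaldehyde | O=Cc1ccc(OCc9ccccc9)cc1 | starting material
24 | (E)-1-(benzyloxy)-4-(2-nitrovinyl)benzene | [O-][N+](=O)/C=C/c1ccc(OCc9ccccc9)cc1 | intermediate
25 | 3,4-bis(benzyloxy)-2-[(1R)-1-[4-(benzyloxy)phenyl]-2-nitroethoxy]-5-[(2R,3R,4R)-3,7,8-tris(benzyloxy)-2-[3,4-bis(benzyloxy)phenyl]chroman-4-yl]benzaldehyde | C(c9ccccc9)Oc1ccc(cc1)[C@H](C[N+](=O)[O-])Oc3c(C=O)cc([C@H]4c5ccc(OCc9ccccc9)c(OCc9ccccc9)c5O[C@H](c6ccc(OCc9ccccc9)c(OCc9ccccc9)c6)[C@@H]4OCc9ccccc9)c(OCc9ccccc9)c3OCc9ccccc9 | intermediate (not isolated)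
26 | (2R,3S,4R)-7,8-bis(benzyloxy)-2-[4-(benzyloxy)phenyl]-3-nitro-6-[(2R,3R,4R)-3,7,8-tris(benzyloxy)-2-[3,4-bis(benzyloxy)phenyl]chroman-4-yl]chroman-4-ol | C(c9ccccc9)Oc1ccc(cc1)[C@H]2Oc3c(cc([C@H]4c5ccc(OCc9ccccc9)c(OCc9ccccc9)c5O[C@H](c6ccc(OCc9ccccc9)c(OCc9ccccc9)c6)[C@@H]4OCc9ccccc9)c(OCc9ccccc9)c3OCc9ccccc9)[C@@H](O)[C@@H]2[N+](=O)[O-] | intermediate
27 | (2R,3R,4R)-7,8-bis(benzyloxy)-2-[4-(benzyloxy)phenyl]-4-(tert-butyldimethylsilyloxy)-3-nitro-6-[(2R,3R,4R)-3,7,8-tris(benzyloxy)-2-[3,4-bis(benzyloxy)phenyl]chroman-4-yl]chroman | C(c9ccccc9)Oc1ccc(cc1)[C@H]2Oc3c(cc([C@H]4c5ccc(OCc9ccccc9)c(OCc9ccccc9)c5O[C@H](c6ccc(OCc9ccccc9)c(OCc9ccccc9)c6)[C@@H]4OCc9ccccc9)c(OCc9ccccc9)c3OCc9ccccc9)[C@@H](O[Si](C)(C)C(C)(C)C)[C@@H]2[N+](=O)[O-] | intermediate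
28 | (2R,4R)-7,8-bis(benzyloxy)-2-[4-(benzyloxy)phenyl]-4-(tert-butyldimethylsilyloxy)-6-[(2R,3R,4R)-3,7,8-tris(benzyloxy)-2-[3,4-bis(benzyloxy)phenyl]chroman-4-yl]chroman-3-one oxime | C(c9ccccc9)Oc1ccc(cc1)[C@H]2Oc3c(cc([C@H]4c5ccc(OCc9ccccc9)c(OCc9ccccc9)c5O[C@H](c6ccc(OCc9ccccc9)c(OCc9ccccc9)c6)[C@@H]4OCc9ccccc9)c(OCc9ccccc9)c3OCc9ccccc9)[C@@H](O[Si](C)(C)C(C)(C)C)C2=NO | intermediate
29 | (2R,4R)-7,8-bis(benzyloxy)-2-[4-(benzyloxy)phenyl]-4-(tert-butyldimethylsilyloxy)-6-[(2R,3R,4R)-3,7,8-tris(benzyloxy)-2-[3,4-bis(benzyloxy)phenyl]chroman-4-yl]chroman-3-one | C(c9ccccc9)Oc1ccc(cc1)[C@H]2Oc3c(cc([C@H]4c5ccc(OCc9ccccc9)c(OCc9ccccc9)c5O[C@H](c6ccc(OCc9ccccc9)c(OCc9ccccc9)c6)[C@@H]4OCc9ccccc9)c(OCc9ccccc9)c3OCc9ccccc9)[C@@H](O[Si](C)(C)C(C)(C)C)C2=O | intermediate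
30 | (2R,3S,4R)-7,8-bis(benzyloxy)-2-[4-(benzyloxy)phenyl]-4-(tert-butyldimethylsilyloxy)-6-[(2R,3R,4R)-3,7,8-tris(benzyloxy)-2-[3,4-bis(benzyloxy)phenyl]chroman-4-yl]chroman-3-ol (all-cis) | C(c9ccccc9)Oc1ccc(cc1)[C@H]2Oc3c(cc([C@H]4c5ccc(OCc9ccccc9)c(OCc9ccccc9)c5O[C@H](c6ccc(OCc9ccccc9)c(OCc9ccccc9)c6)[C@@H]4OCc9ccccc9)c(OCc9ccccc9)c3OCc9ccccc9)[C@@H](O[Si](C)(C)C(C)(C)C)[C@H]2O | intermediate
31 | (2R,3R,4R)-7,8-bis(benzyloxy)-2-[4-(benzyloxy)phenyl]-6-[(2R,3R,4R)-3,7,8-tris(benzyloxy)-2-[3,4-bis(benzyloxy)phenyl]chroman-4-yl]chroman-3,4-diol | C(c9ccccc9)Oc1ccc(cc1)[C@H]2Oc3c(cc([C@H]4c5ccc(OCc9ccccc9)c(OCc9ccccc9)c5O[C@H](c6ccc(OCc9ccccc9)c(OCc9ccccc9)c6)[C@@H]4OCc9ccccc9)c(OCc9ccccc9)c3OCc9ccccc9)[C@@H](O)[C@H]2O | intermediate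
32 | (2R,3R,4R)-6-[(2R,3R,4S)-2-(3,4-dihydroxyphenyl)-3,7,8-trihydroxychroman-4-yl]-2-(4-hydroxyphenyl)chroman-3,4,7,8-tetrol | Oc1ccc([C@H]2Oc3c(cc([C@H]4c5ccc(O)c(O)c5O[C@H](c5ccc(O)c(O)c5)[C@@H]4O)c(O)c3O)[C@@H](O)[C@H]2O)cc1 | target

Total step count: 23 steps. Longest linear sequence: 21 steps (steps 1–5, 7–15 and 17–23).

Steps most likely to fail

Step 17. The crowded, electron-rich phenol may add only slowly, reversible oxa-Michael addition may erode the selectivity at C2, and the adduct may lose water to the 3-nitro-2H-chromene. The fallback sets out from 22 and comes back at 27; it makes the C3–C4 bond first with a different source of chirality and closes ring C last. The phenol of 22 would be silylated (TBSCl, imidazole, DMF) to the O-silyl salicylaldehyde F1. A copper–bis(oxazoline)-catalysed asymmetric Henry reaction with nitromethane (Cu(OAc)2·H2O, indane-derived bis(oxazoline) ligand, EtOH, rt) should give the (R)-nitro alcohol F2, which is silylated (TBSOTf, 2,6-lutidine) to the bis-silyl ether F3. Condensation of F3 with 23 (n-BuNH2, AcOH, toluene, 4 Å sieves) would give the nitroalkene F4. Cs2CO3 in DMF/H2O would then cleave only the aryl silyl ether, and the phenoxide should add to the nitroalkene in a 6-endo oxa-Michael closure. Equilibration of C3, and of C2 through reversible ring opening, should deliver the all-equatorial 27.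

Step 19. Under triethylamine the nitronate may expel the C4 silanolate or open ring C by retro-oxa-Michael reaction before it is reduced. The fallback sets out from 27 and comes back at 29, bypassing 28 and avoiding nitronate chemistry. The nitro group would be reduced to the primary amine F5 with nickel boride (NiCl2·6H2O, NaBH4, MeOH/THF, 0 °C). Quinone-mediated transamination with 3,5-di-tert-butyl-1,2-benzoquinone (MeOH/THF, rt) should give, after prototropic shift, the N-(2-hydroxyaryl) ketimine F6, which aqueous oxalic acid hydrolyses to 29.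

Step 7. Transmetalation and insertion may be slow with the hindered ortho-alkoxy boronic acid and the donor-substituted coumarin, so that protodeboronation consumes the boronic acid. The fallback sets out from 10 and 8 and comes back at 11; it separates C–C bond formation from the creation of the stereocentre. Oxidative Heck (Fujiwara–Moritani-type) coupling (Pd(OAc)2, 1,10-phenanthroline, O2, DMF, 80 °C) would give the 4-arylcoumarin F7. Copper hydride-catalysed asymmetric conjugate reduction (Cu(OAc)2·H2O, DTBM-SEGPHOS in the enantiomer that gives the 4S lactone, (EtO)2MeSiH, t-BuOH, toluene) should then give 11.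

Further compounds

F1 | step 17 | 3,4-bis(benzyloxy)-2-(tert-butyldimethylsilyloxy)-5-[(2R,3R,4R)-3,7,8-tris(benzyloxy)-2-[3,4-bis(benzyloxy)phenyl]chroman-4-yl]benzaldehyde | CC(C)(C)[Si](C)(C)Oc1c(OCc9ccccc9)c(OCc9ccccc9)c([C@H]4c5ccc(OCc9ccccc9)c(OCc9ccccc9)c5O[C@H](c6ccc(OCc9ccccc9)c(OCc9ccccc9)c6)[C@@H]4OCc9ccccc9)cc1C=O
F2 | step 17 | (1R)-1-[3,4-bis(benzyloxy)-2-(tert-butyldimethylsilyloxy)-5-(upper unit)phenyl]-2-nitroethanol | CC(C)(C)[Si](C)(C)Oc1c(OCc9ccccc9)c(OCc9ccccc9)c([C@H]4c5ccc(OCc9ccccc9)c(OCc9ccccc9)c5O[C@H](c6ccc(OCc9ccccc9)c(OCc9ccccc9)c6)[C@@H]4OCc9ccccc9)cc1[C@@H](O)C[N+](=O)[O-]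
F3 | step 17 | (1R)-1-[3,4-bis(benzyloxy)-2-(tert-butyldimethylsilyloxy)-5-(upper unit)phenyl]-1-(tert-butyldimethylsilyloxy)-2-nitroethane | CC(C)(C)[Si](C)(C)Oc1c(OCc9ccccc9)c(OCc9ccccc9)c([C@H]4c5ccc(OCc9ccccc9)c(OCc9ccccc9)c5O[C@H](c6ccc(OCc9ccccc9)c(OCc9ccccc9)c6)[C@@H]4OCc9ccccc9)cc1[C@@H](O[Si](C)(C)C(C)(C)C)C[N+](=O)[O-]
F4 | step 17 | (1R)-1-[3,4-bis(benzyloxy)-2-(tert-butyldimethylsilyloxy)-5-(upper unit)phenyl]-3-[4-(benzyloxy)phenyl]-1-(tert-butyldimethylsilyloxy)-2-nitroprop-2-ene (alkene geometry not controlled) | CC(C)(C)[Si](C)(C)Oc1c(OCc9ccccc9)c(OCc9ccccc9)c([C@H]4c5ccc(OCc9ccccc9)c(OCc9ccccc9)c5O[C@H](c6ccc(OCc9ccccc9)c(OCc9ccccc9)c6)[C@@H]4OCc9ccccc9)cc1[C@@H](O[Si](C)(C)C(C)(C)C)C(=Cc1ccc(OCc9ccccc9)cc1)[N+](=O)[O-]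
F5 | step 19 | 3-amino analogue of 27 (2,3-trans-3,4-trans): 7,8-bis(benzyloxy)-2-[4-(benzyloxy)phenyl]-4-(tert-butyldimethylsilyloxy)-6-(upper unit)chroman-3-amine | C(c9ccccc9)Oc1ccc(cc1)[C@H]2Oc3c(cc([C@H]4c5ccc(OCc9ccccc9)c(OCc9ccccc9)c5O[C@H](c6ccc(OCc9ccccc9)c(OCc9ccccc9)c6)[C@@H]4OCc9ccccc9)c(OCc9ccccc9)c3OCc9ccccc9)[C@@H](O[Si](C)(C)C(C)(C)C)[C@@H]2N
F6 | step 19 | N-(3,5-di-tert-butyl-2-hydroxyphenyl) ketimine of 29 | C(c9ccccc9)Oc1ccc(cc1)[C@H]2Oc3c(cc([C@H]4c5ccc(OCc9ccccc9)c(OCc9ccccc9)c5O[C@H](c6ccc(OCc9ccccc9)c(OCc9ccccc9)c6)[C@@H]4OCc9ccccc9)c(OCc9ccccc9)c3OCc9ccccc9)[C@@H](O[Si](C)(C)C(C)(C)C)C2=Nc1cc(C(C)(C)C)cc(C(C)(C)C)c1O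
F7 | step 7 | 7,8-bis(benzyloxy)-4-[2,3-bis(benzyloxy)-4-(methoxymethoxy)phenyl]coumarin | O=c1cc(-c3ccc(OCOC)c(OCc9ccccc9)c3OCc9ccccc9)c2ccc(OCc9ccccc9)c(OCc9ccccc9)c2o1
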